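(The data were computed with constants of no real substance, and the scatter is random.)

| flask | starting material | partner | temperature | remark | time |
|---|---|---|---|---|---|
| alpha | 0.34 M | 1.05 equiv | 75 °C | run made earlier |  |
| beta | 0.75 M | 1.05 equiv | 95 °C | run made earlier |  |
| gamma | 0.50 M | 1.6 equiv | 75 °C | run made earlier |  |
| dawn | 0.50 M | 1.05 equiv | 80 °C |  | 10 min |
| winter | 0.50 M | 1.05 equiv | 110 °C |  | 10 min |

| run | time / min | target / % |
|---|---|---|
| alpha | 3.00 | 1.9 |
| alpha | 8.00 | 5.1 |
| alpha | 15.0 | 8.6 |
| alpha | 25.0 | 10.3 |
| alpha | 30.0 | 12.0 |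
| alpha | 50.0 | 17.3 |
| alpha | 60.0 | 17.9 |
| beta | 3.00 | 11.2 |
| beta | 6.00 | 17.6 |
| beta | 8.00 | 19.4 |
| beta | 12.0 | 22.2 |
| beta | 15.0 | 24.1 |
| beta | 20.0 | 24.1 |
| gamma | 5.00 | 3.7 |
| gamma | 15.0 | 8.2 |
| gamma | 30.0 | 12.8 |
| gamma | 50.0 | 16.1 |
| gamma | 60.0 | 17.2 |

(readings scatter by 0.5 percentage points)



- the flask that ends with the higher amount of target, in percent of the starting material charged, or "neither" when 2 percentage points or less lies between them (dawn / winter / neither)
- final target, as a percentage of the starting material charged, in dawn
- final target, as a percentage of the starting material charged, in winter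

**Early slope.** At early times I read a flask by a bench rule: target equals early slope times time, the early slope being the fraction of the charge that becomes target per minute. The alpha and gamma runs read 8.6% and 8.2% at 15.0 min, a gap smaller than the scatter of one reading, 0.5 percentage points, although their concentrations and partner loadings differ. So I took one slope per temperature. Alpha gave 0.00637 min⁻¹ at 75 °C and beta gave 0.0373 min⁻¹ at 95 °C, a factor of 5.86. Assuming the same factor for each equal step of temperature, I got for dawn, at 80 °C, an early slope of 0.00992 min⁻¹, which gives 9.92% in 10 min.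

**The border.** With partner at 1.05 equiv, the starting material is the reagent charged in the smaller amount, the limiting reagent, and I took target to be bounded by its charge. Yet the same rule gives winter a slope of 0.141 min⁻¹, hence 141% in 10 min, more than the charge. I therefore compared the time with the time the slope needs to reach the highest reading of a nearby run, and put the border where this ratio reaches one. For dawn, using alpha's 17.9%, this ratio is 0.554. Alpha at 15.0 min had a ratio of 0.534 and stood at 0.899 of its straight rule, so I expected dawn near 8.92%. For winter, using beta's 24.1%, the ratio is 5.85, far past the border, so the slope told me little there. Its slope is steeper than beta's, so I judged that winter would end above beta's reading, and so ahead of dawn.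

**The forecast.** The forecast named winter, with 9% for dawn and 28.5% for winter, holding that in winter “the plateau is reached by 10 min”.

**The flasks.** Dawn gave 8.90% and winter 36.2%, so winter ended higher.

    intermediate A ⇌ intermediate B (k = 0.00140 s⁻¹, Ea = 104 kJ mol⁻¹)
    starting material → target (k = 0.00350 s⁻¹, Ea = 109 kJ mol⁻¹)
    starting material ⇌ intermediate A (K = 1.10, k = 0.00280 s⁻¹, Ea = 120 kJ mol⁻¹, ΔH = −9.00 kJ mol⁻¹)
    starting material ⇌ intermediate B (K = 4.50, k = 0.00910 s⁻¹, Ea = 103 kJ mol⁻¹, ΔH = −90.0 kJ mol⁻¹)
    partner + intermediate A ⇌ intermediate C (K = 1.30 M⁻¹, k = 0.00620 M⁻¹ s⁻¹, Ea = 61.0 kJ mol⁻¹, ΔH = −18.0 kJ mol⁻¹)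
    (constants at 110 °C)

Dawn's result was 0.897 of the straight rule. Winter, past its border, held 28.0% of target at 5.00 min and 36.2% at 10.0 min. The reading of dawn at 4.0 min lies inside the border, at a ratio of 0.222; there the same early slope gives 3.97%, and the flask held 4.14%.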